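**Plan**

- Retrosynthesis: after the 4'-O–Si bond, ring C is cut at C3–C4 and at C2=C3. C3, with its methoxy group, lies between two acyl-level carbons (C4 on ring A, C2 on ring B), so it can come from Ph3P=CHOMe and an O-aroylsalicyloyl chloride.
- The ester bond O1–C2 is cut next (ring B as O-silylated vanilloyl chloride), and the COCl carbon is traced back to CHO. Ring A goes back to 2-methoxyresorcinol by cutting O7–prenyl, C4a–CHO and C5–O.
- Forward: ring A is oxygenated at C5, formylated and prenylated (steps 1–6), and ring B is attached through the ester (steps 7–9). The aldehyde is raised to the acid chloride (steps 10–11), ring C (the only ring formed) is closed by the ylide (steps 12–13), and desilylation finishes the route (step 14).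
- Stereochemistry: the target has no stereocentre and the prenyl double bond has no E/Z isomers. Only regiochemistry is at issue; it comes from the symmetry of the resorcinol, the sterically governed borylation and the hydrogen-bonded 2-OH of the salicylaldehyde.

Key step: step 13

Remark: flavone numbering (O1, C2 to C8a, primed ring B) is used for positions of the target. Ylide 19 is prepared in its own flask as a THF solution and used at once; this is counted as step 12.

**Route**

Step 1
Reactants: 1 2-methoxyresorcinol
Product: 2 2-methoxy-1,3-bis(methoxymethoxy)benzene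
Conditions: MOMCl (2.5 equiv), iPr2NEt, CH2Cl2, 0 °C to rt
Reagents that add atoms: chloromethyl methyl ether, COCCl
Why: O-alkylation of both phenols with the reactive α-chloro ether (MOM protection) removes the acidic OH groups before C–H borylation and provides the ortho-directing groups used in step 4.

Step 2
Reactants: 2 2-methoxy-1,3-bis(methoxymethoxy)benzene
Product: 4 4-methoxy-3,5-bis(methoxymethoxy)phenol, via aryl pinacol boronate 3 (not isolated)
Conditions: [Ir(OMe)(cod)]2 (1.5 mol %), 4,4'-di-tert-butyl-2,2'-bipyridine (3 mol %), B2pin2 (1.0 equiv), THF, 80 °C; then NaOH, H2O2, THF/H2O, 0 °C to rt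
Reagents that add atoms: bis(pinacolato)diboron, CC1(C)OB(OC1(C)C)B1OC(C)(C)C(C)(C)O1 (its boryl group is carried by 3 only); hydrogen peroxide, OO
Why: Sterically governed iridium-catalysed aromatic C–H borylation should take the only ring C–H without an ortho substituent (C5 of the 1,2,3-trisubstituted arene), and alkaline peroxide then converts C–B into C–OH without touching the base-stable MOM acetals (C–H borylation/oxidation sequence).

Step 3
Reactants: 4 4-methoxy-3,5-bis(methoxymethoxy)phenol
Product: 5 2,5-dimethoxy-1,3-bis(methoxymethoxy)benzene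
Conditions: MeI, K2CO3, acetone, 50 °C
Reagents that add atoms: iodomethane, CI
Why: Williamson methylation of the only free phenol installs the methoxy group that becomes 5-OMe of the flavone.

Step 4
Reactants: 5 2,5-dimethoxy-1,3-bis(methoxymethoxy)benzene
Product: 7 3,6-dimethoxy-2,4-bis(methoxymethoxy)benzaldehyde, via aryllithium 6 (not isolated)
Conditions: n-BuLi, TMEDA, THF, 0 °C; DMF, −78 °C to rt; aq NH4Cl
Reagents that add atoms: N,N-dimethylformamide, CN(C)C=O; n-butyllithium, CCCC[Li] (its lithium is carried by 6 only)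
Why: Directed ortho-metalation is unambiguous because the two remaining ring hydrogens are equivalent and each lies between an OMOM and an OMe group, and formylation of the aryllithium with DMF should give the aldehyde.

Step 5
Reactants: 7 3,6-dimethoxy-2,4-bis(methoxymethoxy)benzaldehyde
Product: 8 2,4-dihydroxy-3,6-dimethoxybenzaldehyde
Conditions: HCl (1.25 M in MeOH), 45 °C; then H2O
Reagents that add atoms: none
Why: Acid-catalysed acetal exchange with methanol (MOM cleavage) frees both phenols while the formaldehyde unit leaves as volatile dimethoxymethane and so cannot alkylate the electron-rich ring, and the aqueous work-up returns any dimethyl acetal to the aldehyde.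

Step 6
Reactants: 8 2,4-dihydroxy-3,6-dimethoxybenzaldehyde; 9 prenyl bromide (1-bromo-3-methylbut-2-ene)
Product: 10 2-hydroxy-3,6-dimethoxy-4-(3-methylbut-2-enyloxy)benzaldehyde
Conditions: 9 (1.05 equiv), K2CO3 (1.1 equiv), acetone, rt to 40 °C
Reagents that add atoms: none
Why: Williamson etherification should select the 4-OH, which is the more acidic (para to the formyl group) and is not held in the hydrogen bond to the carbonyl, as is general for 2,4-dihydroxybenzaldehydes.

Step 7
Reactants: 11 vanillic acid (4-hydroxy-3-methoxybenzoic acid)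
Product: 13 3-methoxy-4-(triisopropylsilyloxy)benzoic acid, via bis-silylated vanillic acid 12 (not isolated)
Conditions: TIPSCl (2.3 equiv), imidazole, DMF, rt; then K2CO3, MeOH/THF/H2O, rt; 1 M HCl to pH 4
Reagents that add atoms: chlorotriisopropylsilane, CC(C)[Si](Cl)(C(C)C)C(C)C
Why: Silylation of both the phenol and the acid, followed by selective hydrolysis of the far more labile silyl ester, should leave the robust aryl triisopropylsilyl ether in place (silyl protection with ester cleavage).

Step 8
Reactants: 13 3-methoxy-4-(triisopropylsilyloxy)benzoic acid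
Product: 14 3-methoxy-4-(triisopropylsilyloxy)benzoyl chloride
Conditions: (COCl)2, DMF (cat.), CH2Cl2, 0 °C to rt; concentrate
Reagents that add atoms: oxalyl chloride, O=C(Cl)C(Cl)=O
Why: Acid chloride formation through the Vilsmeier-type chloroiminium catalyst is standard for silyloxybenzoic acids, and the hindered aryl silyl ether should tolerate the HCl released.

Step 9
Reactants: 10 2-hydroxy-3,6-dimethoxy-4-(3-methylbut-2-enyloxy)benzaldehyde; 14 3-methoxy-4-(triisopropylsilyloxy)benzoyl chloride
Product: 15 2-formyl-3,6-dimethoxy-5-(3-methylbut-2-enyloxy)phenyl 3-methoxy-4-(triisopropylsilyloxy)benzoate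
Conditions: Et3N, DMAP (cat.), CH2Cl2, 0 °C to rt
Reagents that add atoms: none
Why: DMAP-catalysed O-acylation by the acylpyridinium ion should overcome the hydrogen bond and the two ortho substituents of the remaining phenol, as in the aroylation of 2-hydroxyaryl carbonyl compounds for flavone synthesis, and it forms the future O1–C2 bond.

Step 10
Reactants: 15 2-formyl-3,6-dimethoxy-5-(3-methylbut-2-enyloxy)phenyl 3-methoxy-4-(triisopropylsilyloxy)benzoate
Product: 16 3,6-dimethoxy-2-{[3-methoxy-4-(triisopropylsilyloxy)benzoyl]oxy}-4-(3-methylbut-2-enyloxy)benzoic acid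
Conditions: NaClO2, NaH2PO4, 2-methyl-2-butene (30 equiv), t-BuOH/THF/H2O, 0 °C to rt
Reagents that add atoms: sodium chlorite, [Na+].[O-]Cl=O
Why: Pinnick oxidation converts the aldehyde to the acid at about pH 4, where the aryl ester and silyl ether are stable, while the large excess of 2-methyl-2-butene should intercept HOCl before it reaches the prenyl double bond or the activated ring.

Step 11
Reactants: 16 3,6-dimethoxy-2-{[3-methoxy-4-(triisopropylsilyloxy)benzoyl]oxy}-4-(3-methylbut-2-enyloxy)benzoic acid
Product: 17 2-(chlorocarbonyl)-3,6-dimethoxy-5-(3-methylbut-2-enyloxy)phenyl 3-methoxy-4-(triisopropylsilyloxy)benzoate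
Conditions: 1-chloro-N,N,2-trimethylprop-1-en-1-amine (1.2 equiv), CH2Cl2, 0 °C to rt; concentrate, use crude
Reagents that add atoms: 1-chloro-N,N,2-trimethylprop-1-en-1-amine, CC(C)=C(Cl)N(C)C
Why: The α-chloroenamine converts the acid to the acid chloride under neutral conditions with only an inert amide as co-product, so no HCl is present to add to or cleave the prenyl ether (acid chloride formation with the Ghosez reagent).

Step 12
Reactants: 18 (methoxymethyl)triphenylphosphonium chloride
Product: 19 methoxymethylenetriphenylphosphorane (THF solution, used at once)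
Conditions: NaN(SiMe3)2, THF, 0 °C
Reagents that add atoms: none
Why: Deprotonation of the phosphonium salt by the hindered amide base is the standard, lithium-free way to generate this ylide, which is kept cold because it decomposes on standing at room temperature.

Step 13
Reactants: 17 2-(chlorocarbonyl)-3,6-dimethoxy-5-(3-methylbut-2-enyloxy)phenyl 3-methoxy-4-(triisopropylsilyloxy)benzoate; 19 methoxymethylenetriphenylphosphorane
Product: 22 3,5,8,3'-tetramethoxy-7-(3-methylbut-2-enyloxy)-4'-(triisopropylsilyloxy)flavone, via acylphosphonium chloride 20 (not isolated), via keto ylide 21 (not isolated)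
Conditions: 19 (2.1 equiv), THF, −78 °C, 17 added slowly, then rt; filter; toluene, 110 °C
Reagents that add atoms: none
Why: Added cold to two equivalents of 19, the acid chloride (far more electrophilic than the aryl ester) is C-acylated to phosphonium salt 20, which the second equivalent of 19 deprotonates to the α-methoxy β-keto ylide 21, so C3 arrives bonded to C4 and already carrying its OMe. On heating, the ylide carbon of 21 adds to the adjacent aryl ester carbonyl in a 6-exo-trig closure that forms ring C, and the oxaphosphetane collapses to the C2=C3 double bond with loss of Ph3PO; the oxygen lost is the ester C=O oxygen, and the phenolic oxygen remains as O1. The closest known reaction type is the chromone and flavone synthesis from O-acylsalicylic acid derivatives and phosphorus ylides by C-acylation and intramolecular Wittig olefination of the ester, run here with an α-methoxy ylide, whose donor group should make the keto ylide more nucleophilic. No stereocentre is created. The step needs first attack at the acid chloride and not at the ester, secured by the reactivity gap at −78 °C and by adding 17 to the ylide, and it needs an ester to be olefinated, which the six-membered transition state and the gain of the aromatic 4-pyranone favour.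

Step 14
Reactants: 22 3,5,8,3'-tetramethoxy-7-(3-methylbut-2-enyloxy)-4'-(triisopropylsilyloxy)flavone
Product: 23 4'-hydroxy-3,5,8,3'-tetramethoxy-7-prenyloxyflavone
Conditions: Bu4NF, AcOH, THF, 0 °C to rt
Reagents that add atoms: none
Why: Fluoride cleaves the aryl Si–O bond (desilylation), and the acetic acid buffer protonates the phenoxide as it forms, so the prenyl ether, the methyl ethers and the pyranone should be untouched.

**Compound list**

1 | 2-methoxyresorcinol | COc1c(O)cccc1O | starting material
2 | 2-methoxy-1,3-bis(methoxymethoxy)benzene | COCOc1cccc(OCOC)c1OC | intermediate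
3 | 2-[4-methoxy-3,5-bis(methoxymethoxy)phenyl]-4,4,5,5-tetramethyl-1,3,2-dioxaborolane | COCOc1cc(B2OC(C)(C)C(C)(C)O2)cc(OCOC)c1OC | intermediate
4 | 4-methoxy-3,5-bis(methoxymethoxy)phenol | COCOc1cc(O)cc(OCOC)c1OC | intermediate
5 | 2,5-dimethoxy-1,3-bis(methoxymethoxy)benzene | COCOc1cc(OC)cc(OCOC)c1OC | intermediate
6 | [3,6-dimethoxy-2,4-bis(methoxymethoxy)phenyl]lithium | [Li]c1c(OC)cc(OCOC)c(OC)c1OCOC | intermediate
7 | 3,6-dimethoxy-2,4-bis(methoxymethoxy)benzaldehyde | O=Cc1c(OC)cc(OCOC)c(OC)c1OCOC | intermediate
8 | 2,4-dihydroxy-3,6-dimethoxybenzaldehyde | O=Cc1c(OC)cc(O)c(OC)c1O | intermediate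
9 | prenyl bromide (1-bromo-3-methylbut-2-ene) | CC(C)=CCBr | starting material
10 | 2-hydroxy-3,6-dimethoxy-4-(3-methylbut-2-enyloxy)benzaldehyde | O=Cc1c(OC)cc(OCC=C(C)C)c(OC)c1O | intermediate
11 | vanillic acid | COc1cc(C(=O)O)ccc1O | starting material
12 | triisopropylsilyl 3-methoxy-4-(triisopropylsilyloxy)benzoate | COc1cc(C(=O)O[Si](C(C)C)(C(C)C)C(C)C)ccc1O[Si](C(C)C)(C(C)C)C(C)C | intermediate
13 | 3-methoxy-4-(triisopropylsilyloxy)benzoic acid | COc1cc(C(=O)O)ccc1O[Si](C(C)C)(C(C)C)C(C)C | intermediate
14 | 3-methoxy-4-(triisopropylsilyloxy)benzoyl chloride | COc1cc(C(Cl)=O)ccc1O[Si](C(C)C)(C(C)C)C(C)C | intermediate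
15 | 2-formyl-3,6-dimethoxy-5-(3-methylbut-2-enyloxy)phenyl 3-methoxy-4-(triisopropylsilyloxy)benzoate | COc1cc(C(=O)Oc2c(OC)c(OCC=C(C)C)cc(OC)c2C=O)ccc1O[Si](C(C)C)(C(C)C)C(C)C | intermediate
16 | 3,6-dimethoxy-2-{[3-methoxy-4-(triisopropylsilyloxy)benzoyl]oxy}-4-(3-methylbut-2-enyloxy)benzoic acid | COc1cc(C(=O)Oc2c(OC)c(OCC=C(C)C)cc(OC)c2C(=O)O)ccc1O[Si](C(C)C)(C(C)C)C(C)C | intermediate
17 | 2-(chlorocarbonyl)-3,6-dimethoxy-5-(3-methylbut-2-enyloxy)phenyl 3-methoxy-4-(triisopropylsilyloxy)benzoate | COc1cc(C(=O)Oc2c(OC)c(OCC=C(C)C)cc(OC)c2C(Cl)=O)ccc1O[Si](C(C)C)(C(C)C)C(C)C | intermediate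
18 | (methoxymethyl)triphenylphosphonium chloride | [Cl-].COC[P+](c1ccccc1)(c1ccccc1)c1ccccc1 | starting material
19 | methoxymethylenetriphenylphosphorane | COC=P(c1ccccc1)(c1ccccc1)c1ccccc1 | intermediate
20 | {1-methoxy-2-[3,6-dimethoxy-2-{[3-methoxy-4-(triisopropylsilyloxy)benzoyl]oxy}-4-(3-methylbut-2-enyloxy)phenyl]-2-oxoethyl}triphenylphosphonium chloride | [Cl-].COc1cc(C(=O)Oc2c(OC)c(OCC=C(C)C)cc(OC)c2C(=O)C(OC)[P+](c3ccccc3)(c3ccccc3)c3ccccc3)ccc1O[Si](C(C)C)(C(C)C)C(C)C | intermediate
21 | 2-[2-methoxy-2-(triphenylphosphoranylidene)acetyl]-3,6-dimethoxy-5-(3-methylbut-2-enyloxy)phenyl 3-methoxy-4-(triisopropylsilyloxy)benzoate | COc1cc(C(=O)Oc2c(OC)c(OCC=C(C)C)cc(OC)c2C(=O)C(OC)=P(c3ccccc3)(c3ccccc3)c3ccccc3)ccc1O[Si](C(C)C)(C(C)C)C(C)C | intermediate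
22 | 3,5,8,3'-tetramethoxy-7-(3-methylbut-2-enyloxy)-4'-(triisopropylsilyloxy)flavone | COc1cc(-c2oc3c(OC)c(OCC=C(C)C)cc(OC)c3c(=O)c2OC)ccc1O[Si](C(C)C)(C(C)C)C(C)C | intermediate
23 | 4'-hydroxy-3,5,8,3'-tetramethoxy-7-prenyloxyflavone | COc1cc(-c2oc3c(OC)c(OCC=C(C)C)cc(OC)c3c(=O)c2OC)ccc1O | target

**Step count**

Total: 14 steps (ylide generation included). Longest linear sequence: 11 steps (1–6, 9–11, 13, 14).

**Steps most likely to fail**

Step 13. The α-methoxy keto ylide may form but then fail to add to the electron-rich aryl ester carbonyl, or decompose on prolonged heating. The free ylide may also attack the ester in competition with the hindered acid chloride. The fallback closes ring C by Baker–Venkataraman chemistry and sets out from acid chloride 17. CH2N2 with Et3N in Et2O at 0 °C would give 2-(diazoacetyl)-3,6-dimethoxy-5-(3-methylbut-2-enyloxy)phenyl 3-methoxy-4-(triisopropylsilyloxy)benzoate F1. Rh2(OAc)4-catalysed O–H insertion in MeOH would give 2-(methoxyacetyl)-3,6-dimethoxy-5-(3-methylbut-2-enyloxy)phenyl 3-methoxy-4-(triisopropylsilyloxy)benzoate F2. LiN(SiMe3)2 in THF would then bring about the 1,5-acyl shift to 1-[2-hydroxy-3,6-dimethoxy-4-(3-methylbut-2-enyloxy)phenyl]-2-methoxy-3-[3-methoxy-4-(triisopropylsilyloxy)phenyl]propane-1,3-dione F3. Cyclodehydration with pyridinium p-toluenesulfonate in toluene at 80 °C returns to the route at silyl flavone 22.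

Step 10. Electrophilic chlorine released during the chlorite oxidation may add to the prenyl double bond or substitute the activated ring position faster than the scavenger removes it, and the doubly ortho-substituted aldehyde may oxidise slowly. The fallback sets the acid oxidation level before acylation, with an oxidant that ignores alkenes, and sets out from phenol aldehyde 10. Ag2O in aqueous NaOH would give 2-hydroxy-3,6-dimethoxy-4-(3-methylbut-2-enyloxy)benzoic acid F7. O-Aroylation of this salicylic acid with acid chloride 14 in pyridine, the usual way to O-acylsalicylic acids, rejoins the route at acid 16 (steps 9 and 10 are replaced).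

Step 2. The C–H borylation may stall or be drawn ortho by coordination of a MOM oxygen, or the acetals may suffer during the oxidative work-up. The fallback brings in the C5 oxygen by amide-directed ortho-metalation and sets out from 2. Lithiation (n-BuLi, TMEDA) and quenching with ClCONEt2 would give N,N-diethyl-3-methoxy-2,4-bis(methoxymethoxy)benzamide F4. Amide-directed lithiation (s-BuLi, TMEDA, −78 °C), boration with B(OMe)3 and oxidation with H2O2 would give N,N-diethyl-6-hydroxy-3-methoxy-2,4-bis(methoxymethoxy)benzamide F5. MeI with K2CO3 would give N,N-diethyl-3,6-dimethoxy-2,4-bis(methoxymethoxy)benzamide F6. Reduction of the tertiary amide with Cp2Zr(H)Cl returns to the route at aldehyde 7 (steps 2 to 4 are replaced).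

**Further compounds**

F1 | step 13 | 2-(diazoacetyl)-3,6-dimethoxy-5-(3-methylbut-2-enyloxy)phenyl 3-methoxy-4-(triisopropylsilyloxy)benzoate | COc1cc(C(=O)Oc2c(OC)c(OCC=C(C)C)cc(OC)c2C(=O)C=[N+]=[N-])ccc1O[Si](C(C)C)(C(C)C)C(C)C
F2 | step 13 | 2-(methoxyacetyl)-3,6-dimethoxy-5-(3-methylbut-2-enyloxy)phenyl 3-methoxy-4-(triisopropylsilyloxy)benzoate | COc1cc(C(=O)Oc2c(OC)c(OCC=C(C)C)cc(OC)c2C(=O)COC)ccc1O[Si](C(C)C)(C(C)C)C(C)C
F3 | step 13 | 1-[2-hydroxy-3,6-dimethoxy-4-(3-methylbut-2-enyloxy)phenyl]-2-methoxy-3-[3-methoxy-4-(triisopropylsilyloxy)phenyl]propane-1,3-dione | COc1cc(C(=O)C(OC)C(=O)c2c(OC)cc(OCC=C(C)C)c(OC)c2O)ccc1O[Si](C(C)C)(C(C)C)C(C)C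
F4 | step 2 | N,N-diethyl-3-methoxy-2,4-bis(methoxymethoxy)benzamide | CCN(CC)C(=O)c1ccc(OCOC)c(OC)c1OCOC
F5 | step 2 | N,N-diethyl-6-hydroxy-3-methoxy-2,4-bis(methoxymethoxy)benzamide | CCN(CC)C(=O)c1c(O)cc(OCOC)c(OC)c1OCOC
F6 | step 2 | N,N-diethyl-3,6-dimethoxy-2,4-bis(methoxymethoxy)benzamide | CCN(CC)C(=O)c1c(OC)cc(OCOC)c(OC)c1OCOC
F7 | step 10 | 2-hydroxy-3,6-dimethoxy-4-(3-methylbut-2-enyloxy)benzoic acid | OC(=O)c1c(OC)cc(OCC=C(C)C)c(OC)c1O
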